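Assumption: the target is achiral (no stereocentre, no stable atropisomer), so there is no enantiomer to control; the only stereo-element on the route is the E-alkene of the chalcone.

**Retrosynthetic overview**
1. Target ⇐ 3,5,7,8,2',4'-hexamethoxyflavone by chelation-controlled cleavage of the peri 5-OMe; hexamethoxyflavone ⇐ flavonol by 3-O-methylation.
2. Flavonol ⇐ 5,7,8,2',4'-pentamethoxyflavone by C3 oxygenation (epoxidation, then ring opening).
3. Flavone ⇐ 2'-hydroxychalcone by oxidative cyclisation (O1–C2 bond); ring C is the only ring built, and it is closed here.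
4. Chalcone ⇐ Claisen–Schmidt aldol condensation of 2-hydroxy-3,4,6-trimethoxyacetophenone (ring A) with 2,4-dimethoxybenzaldehyde (ring B); this is the fragment-joining C–C bond.
5. Acetophenone ⇐ 1,2,3,5-tetramethoxybenzene (Friedel–Crafts acylation with ortho-demethylation) ⇐ 3,4,5-trimethoxyphenol; rings A and B are bought as arenes.

**Route**

Step 1
Reactants: 1 3,4,5-trimethoxyphenol
Product: 2 1,2,3,5-tetramethoxybenzene
Conditions: MeI (1.5 eq), K2CO3 (2 eq), DMF, rt, 12 h
Reagents that add atoms: iodomethane, CI
Why: Williamson O-methylation of an unhindered phenoxide is clean and gives a symmetrical arene whose two free positions are equivalent.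

Step 2
Reactants: 2 1,2,3,5-tetramethoxybenzene
Product: 4 2-hydroxy-3,4,6-trimethoxyacetophenone, via 2,3,4,6-tetramethoxyacetophenone 3 (not isolated)
Conditions: AcCl (1.2 eq), AlCl3 (2.5 eq), Et2O, 0 °C → rt, 24 h; then ice/2 M HCl
Reagents that add atoms: acetyl chloride, CC(=O)Cl
Why: Friedel–Crafts acylation can only occur at the two equivalent free positions, and AlCl3 chelated to the new carbonyl then cleaves the ortho methoxy that is squeezed between the acetyl and a second OMe (the more hindered, out-of-plane one) in a Lewis-acid ether cleavage that stops at the chelated mono-phenol.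

Step 3
Reactants: 4 2-hydroxy-3,4,6-trimethoxyacetophenone; 5 2,4-dimethoxybenzaldehyde
Product: 7 (E)-2'-hydroxy-2,3',4,4',6'-pentamethoxychalcone, via racemic aldol adduct 6 (not isolated)
Conditions: 50% aq. KOH (10 eq), EtOH, rt, 48 h; then cold 2 M HCl
Reagents that add atoms: none
Why: Claisen–Schmidt crossed aldol condensation, in which the methyl ketone enolate adds to the non-enolisable aldehyde and the β-hydroxy ketone dehydrates by E1cB to the conjugated, thermodynamically favoured E-enone (the adduct's stereocentre is lost on dehydration).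

Step 4
Reactants: 7 (E)-2'-hydroxy-2,3',4,4',6'-pentamethoxychalcone
Product: 9 5,7,8,2',4'-pentamethoxyflavone, via racemic flavanone 8 (not isolated)
Conditions: I2 (10 mol%), DMSO, 130 °C, 3 h
Reagents that add atoms: none
Why: I2/DMSO oxidative cyclisation of a 2'-hydroxychalcone, i.e. 6-endo oxa-Michael closure to the flavanone followed by α-iodination and HI elimination with DMSO re-oxidising HI, so any flavanone already formed in step 3 converges on the same flavone.

Step 5
Reactants: 9 5,7,8,2',4'-pentamethoxyflavone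
Product: 11 3-hydroxy-5,7,8,2',4'-pentamethoxyflavone, via racemic flavone 2,3-epoxide 10 (not isolated)
Conditions: DMDO (ca. 0.08 M in acetone, 4 eq), CH2Cl2, 0 °C → rt, 24 h; evaporate; then p-TsOH·H2O (10 mol%), CH2Cl2, rt, 1 h
Reagents that add atoms: dimethyldioxirane, CC1(C)OO1
Why: neutral dioxirane epoxidation of the C2=C3 enol-ether bond, then acid-catalysed opening at C2 (oxocarbenium stabilised by O1 and the aryl ring) and loss of H-3 gives the flavonol, which erases both epoxide stereocentres.

Step 6
Reactants: 11 3-hydroxy-5,7,8,2',4'-pentamethoxyflavone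
Product: 12 3,5,7,8,2',4'-hexamethoxyflavone
Conditions: MeI (3 eq), K2CO3 (3 eq), DMF, rt → 40 °C, 8 h
Reagents that add atoms: iodomethane, CI
Why: Williamson O-methylation of the acidic enolic 3-OH, the only free hydroxyl in the molecule.

Step 7
Reactants: 12 3,5,7,8,2',4'-hexamethoxyflavone
Product: 13 5-hydroxy-3,7,8,2',4'-pentamethoxyflavone
Conditions: anhydrous AlCl3 (5 eq), MeCN, rt → 40 °C, 6 h (TLC control); then 2 M HCl, 50 °C, 30 min
Reagents that add atoms: none
Why: Lewis-acid ether cleavage under chelation control, because AlCl3 held in the six-membered chelate between C4=O and the peri 5-OMe activates only that O–CH3 bond for chloride attack, whereas the 3-OMe (poorer five-membered chelate) and the four carbonyl-remote aryl ethers react much more slowly under these mild conditions.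

**Compound list**
1 | 3,4,5-trimethoxyphenol | COc1cc(O)cc(OC)c1OC | starting material
2 | 1,2,3,5-tetramethoxybenzene | COc1cc(OC)c(OC)c(OC)c1 | intermediate
3 | 2,3,4,6-tetramethoxyacetophenone | CC(=O)c1c(OC)cc(OC)c(OC)c1OC | intermediate
4 | 2-hydroxy-3,4,6-trimethoxyacetophenone | CC(=O)c1c(OC)cc(OC)c(OC)c1O | intermediate
5 | 2,4-dimethoxybenzaldehyde | COc1ccc(C=O)c(OC)c1 | starting material
6 | racemic 3-(2,4-dimethoxyphenyl)-3-hydroxy-1-(2-hydroxy-3,4,6-trimethoxyphenyl)propan-1-one (aldol adduct) | COc1ccc(C(O)CC(=O)c2c(O)c(OC)c(OC)cc2OC)c(OC)c1 | intermediate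
7 | (E)-3-(2,4-dimethoxyphenyl)-1-(2-hydroxy-3,4,6-trimethoxyphenyl)prop-2-en-1-one [(E)-2'-hydroxy-2,3',4,4',6'-pentamethoxychalcone] | COc1ccc(/C=C/C(=O)c2c(O)c(OC)c(OC)cc2OC)c(OC)c1 | intermediate
8 | racemic 5,7,8,2',4'-pentamethoxyflavanone | COc1ccc(C2CC(=O)c3c(OC)cc(OC)c(OC)c3O2)c(OC)c1 | intermediate
9 | 5,7,8,2',4'-pentamethoxyflavone | COc1ccc(-c2cc(=O)c3c(OC)cc(OC)c(OC)c3o2)c(OC)c1 | intermediate
10 | racemic 2,3-epoxy-5,7,8,2',4'-pentamethoxyflavanone (flavone 2,3-epoxide, cis-fused oxirane) | COc1ccc(C23Oc4c(OC)c(OC)cc(OC)c4C(=O)C2O3)c(OC)c1 | intermediate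
11 | 3-hydroxy-5,7,8,2',4'-pentamethoxyflavone | COc1ccc(-c2oc3c(OC)c(OC)cc(OC)c3c(=O)c2O)c(OC)c1 | intermediate
12 | 3,5,7,8,2',4'-hexamethoxyflavone | COc1ccc(-c2oc3c(OC)c(OC)cc(OC)c3c(=O)c2OC)c(OC)c1 | intermediate
13 | 5-hydroxy-3,7,8,2',4'-pentamethoxyflavone | COc1ccc(-c2oc3c(OC)c(OC)cc(O)c3c(=O)c2OC)c(OC)c1 | target

**Totals**
Total step count: 7. Longest linear sequence: 7 steps (1 → 13); aldehyde 5 is bought.

**Three steps most likely to fail, with fallbacks**

Step 2 (one-pot acylation and regioselective mono-demethylation; risk of over-demethylation or the wrong ortho ether being cleaved). The fallback sets out from 2 and returns at 4. The C–C bond is made without Lewis acid by directed ortho-lithiation: n-BuLi/TMEDA in THF at 0 °C removes the proton flanked by two methoxy groups to give 2,3,4,6-tetramethoxyphenyllithium F1. This is acylated with N-methoxy-N-methylacetamide (−78 °C → rt, NH4Cl quench) to give 2,3,4,6-tetramethoxyacetophenone 3, now isolated and purified. A separate demethylation with exactly 1.1 eq BCl3 in CH2Cl2 (−78 → 0 °C) then cleaves the doubly flanked ortho ether to give 4.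

Step 5 (DMDO epoxidation of an electron-rich, ortho-substituted flavone; risk of slow conversion or arene over-oxidation). The fallback sets out from 9 and returns at 11, replacing electrophilic oxidation by deprotonation, borylation and oxidation. LDA (1.2 eq, THF, −78 °C) removes H-3 to give 3-lithio-5,7,8,2',4'-pentamethoxyflavone F2. Trapping with B(OMe)3 gives dimethyl (5,7,8,2',4'-pentamethoxyflavon-3-yl)boronate F3. Oxidation of the C–B bond with H2O2/AcOH (0 °C → rt) gives flavonol 11.

Step 7 (discrimination of the 5-OMe from the 3-OMe and the other four ethers). The fallback sets out from 11 and returns at 13, moving the selectivity problem from demethylation to methylation. The flavonol 11, which has no 3-OMe to lose, is treated with AlCl3/MeCN (or BCl3, CH2Cl2, 0 °C) to cleave the peri 5-OMe and give 3,5-dihydroxy-7,8,2',4'-tetramethoxyflavone F4. MeI (1.05 eq) with K2CO3 in acetone at rt then methylates only the 3-OH, because the strongly chelated 5-OH resists alkylation under these conditions, giving 13.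

**Further compounds**
F1 | step 2 | 2,3,4,6-tetramethoxyphenyllithium | [Li]c1c(OC)cc(OC)c(OC)c1OC
F2 | step 5 | 3-lithio-5,7,8,2',4'-pentamethoxyflavone | COc1ccc(-c2oc3c(OC)c(OC)cc(OC)c3c(=O)c2[Li])c(OC)c1
F3 | step 5 | dimethyl (5,7,8,2',4'-pentamethoxyflavon-3-yl)boronate | COc1ccc(-c2oc3c(OC)c(OC)cc(OC)c3c(=O)c2B(OC)OC)c(OC)c1
F4 | step 7 | 3,5-dihydroxy-7,8,2',4'-tetramethoxyflavone | COc1ccc(-c2oc3c(OC)c(OC)cc(O)c3c(=O)c2O)c(OC)c1
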